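**Retrosynthetic overview**

1. Target 32 ⇐ C8 senecioate and C13 acetate on butenolide diol 28 ⇐ saturated lactone 22 (C7=C11 by selenoxide elimination, C13 from formaldehyde; O8 masked as the TEMPO ether).
2. 22 ⇐ acetal 20 ⇐ bromoacetal 18. The strategy rests on C7 carrying C11 between the two oxygenated ring carbons C6 and C8 of the ten-membered ring: a C11 radical tethered through O6 adds to C7 of a C7=C8 ring alkene, and C8 takes up oxygen from TEMPO.
3. 18 ⇐ cyclodecenol 16 ⇐ diene 15: ring closure by metathesis at C7=C8; C6 from vinyl addition to the epoxy aldehyde; C8 from vinyl coupling at C9.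
4. Both cis-oxiranes (C1–C10 and C4–C5) come from Sharpless epoxidation of Z-allylic alcohols with D-(−)-tartrate; the chain comes from nerol, the second Z-alkene from a Still–Gennari olefination.
5. Ring order: the two oxiranes, then the ten-membered carbocycle, then the acetal ring that becomes the butenolide.

Key step: step 14

Remark: germacrane numbering is used throughout (ring C1–C10; C11, C12 and C13 the lactone α-carbon, carbonyl carbon and oxygenated methylene; O6 and O8 the oxygens on C6 and C8). The bromoacetal is a benzyl acetal and carries no C13. The benzyl group allows acid-free unmasking beside the two oxiranes. C13 is added after selenium, so that selenium can be placed syn to H7.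

**Route**

Step 1
Reactants: 1 nerol
Product: 2 neryl tert-butyldiphenylsilyl ether
Conditions: TBDPSCl, imidazole, DMF, 0 °C to rt
Reagents that add atoms: tert-butyl(chloro)diphenylsilane, CC(C)(C)[Si](Cl)(c1ccccc1)c1ccccc1
Why: Standard silylation of the primary allylic alcohol; the silyl ether withstands periodic acid, the phosphonate anion, iBu2AlH and the titanium epoxidation, and keeps the two chain ends distinct.

Step 2
Reactants: 2 neryl TBDPS ether
Product: 3 6,7-epoxyneryl TBDPS ether (racemic at the oxirane)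
Conditions: mCPBA (1.05 equiv), NaHCO3, CH2Cl2, −20 °C
Reagents that add atoms: 3-chloroperbenzoic acid, OOC(=O)c1cccc(Cl)c1
Why: Prilezhaev epoxidation should select the more electron-rich distal alkene, the 2,3-alkene being deactivated by the allylic silyloxy group; the new stereocentre is removed in step 3.

Step 3
Reactants: 3 6,7-epoxyneryl TBDPS ether
Product: 4 (4Z)-6-(tert-butyldiphenylsilyloxy)-4-methylhex-4-enal
Conditions: H5IO6 (1.2 equiv), THF/H2O, 0 °C
Reagents that add atoms: none
Why: Periodic acid opens the oxirane and cleaves the resulting glycol in one pot (Malaprade cleavage), releasing acetone and leaving the Z-alkene and silyl ether untouched.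

Step 4
Reactants: 4 aldehyde; 5 methyl 2-[bis(2,2,2-trifluoroethoxy)phosphoryl]propanoate
Product: 6 methyl (2Z,6Z)-8-(tert-butyldiphenylsilyloxy)-2,6-dimethylocta-2,6-dienoate
Conditions: KN(SiMe3)2, 18-crown-6, THF, −78 °C
Reagents that add atoms: phosphonate 5, COC(=O)C(C)P(=O)(OCC(F)(F)F)OCC(F)(F)F
Why: Still–Gennari olefination under kinetic control should give the Z-2-methyl-2-enoate, placing the ester carbon (future C9) cis to the chain.

Step 5
Reactants: 6 Z,Z-dienoate
Product: 7 (2Z,6Z)-8-(tert-butyldiphenylsilyloxy)-2,6-dimethylocta-2,6-dien-1-ol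
Conditions: iBu2AlH (2.5 equiv), CH2Cl2, −78 °C; Rochelle salt
Reagents that add atoms: none
Why: 1,2-Reduction of the enoate by the aluminium hydride gives the Z-allylic alcohol without change of alkene geometry.

Step 6
Reactants: 7 Z-allylic alcohol
Product: 8 (1S,10R)-cis-epoxy alcohol, [(2R,3S)-3-[(3Z)-5-(tert-butyldiphenylsilyloxy)-3-methylpent-3-enyl]-2-methyloxiran-2-yl]methanol
Conditions: Ti(OiPr)4 (10 mol%), D-(−)-diisopropyl tartrate (12 mol%), t-BuOOH, 4 Å molecular sieves, CH2Cl2, −20 °C
Reagents that add atoms: tert-butyl hydroperoxide, CC(C)(C)OO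
Why: Sharpless asymmetric epoxidation with D-(−)-tartrate should give the (2R,3S) cis-epoxy alcohol (the series enantiomeric to that from L-(+)-tartrate), setting C1 and C10; the distal alkene has no free allylic hydroxyl and is not touched.

Step 7
Reactants: 8 epoxy alcohol; 9 vinylmagnesium bromide
Product: 11 (1S,10R)-allyl epoxide (C9 now carries the vinyl group), via epoxy triflate 10 (not isolated)
Conditions: Tf2O, 2,6-lutidine, CH2Cl2, −78 °C; then CH2=CHMgBr (3 equiv), CuI (0.2 equiv), THF, −78 to −20 °C
Reagents that add atoms: trifluoromethanesulfonic anhydride (stays in 10 only), O=S(=O)(OS(=O)(=O)C(F)(F)F)C(F)(F)F; vinylmagnesium bromide 9, C=C[Mg]Br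
Why: Copper-catalysed displacement of a primary epoxy triflate by a Grignard reagent (Kotsuki-type coupling) is faster than oxirane opening at low temperature and joins the future C8 to C9 without touching C10.

Step 8
Reactants: 11 allyl epoxide
Product: 12 (2Z)-allylic alcohol with the C1–C10 oxirane and the allyl group
Conditions: Bu4NF, THF, 0 °C to rt
Reagents that add atoms: none
Why: Fluoride cleaves the silyl ether; the oxirane and both alkenes are inert.

Step 9
Reactants: 12 allylic alcohol
Product: 13 (1S,4S,5R,10R)-bis-epoxy alcohol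
Conditions: Ti(OiPr)4 (20 mol%), D-(−)-diisopropyl tartrate (24 mol%), t-BuOOH, 4 Å molecular sieves, CH2Cl2, −20 °C
Reagents that add atoms: tert-butyl hydroperoxide, CC(C)(C)OO
Why: A second Sharpless epoxidation with the same tartrate sets C4 and C5 under reagent control (nerol-type Z-allylic alcohol, (2R,3S) product); the minor enantiomer of 12 ends up mainly in a diastereomer, so the major diastereomer should be of high enantiomeric purity.

Step 10
Reactants: 13 bis-epoxy alcohol
Product: 14 bis-epoxy aldehyde (C6 formyl group on the C4–C5 cis-oxirane)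
Conditions: Dess–Martin periodinane, NaHCO3, CH2Cl2, 0 °C
Reagents that add atoms: none
Why: Buffered Dess–Martin oxidation gives the cis-epoxy aldehyde without epimerisation; it is used crude.

Step 11
Reactants: 14 bis-epoxy aldehyde; 9 vinylmagnesium bromide
Product: 15 (6R)-dienol (vinyl carbinol at C6, allyl group on C10)
Conditions: CH2=CHMgBr, THF, −78 °C
Reagents that add atoms: vinylmagnesium bromide 9, C=C[Mg]Br
Why: Felkin–Anh addition, with the oxirane C–O bond anti to the incoming vinyl group, should favour the anti epoxy alcohol of this cis-substituted epoxy aldehyde, which is the 6R carbinol; the minor epimer is removed here or after ring closure.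

Step 12
Reactants: 15 dienol
Product: 16 (1S,4S,5R,6R,10R,7Z)-1,10:4,5-diepoxycyclodec-7-en-6-ol (germacrane numbering)
Conditions: second-generation Grubbs catalyst RuCl2(=CHPh)(PCy3)(H2IMes) (10 mol%), 1,4-benzoquinone (20 mol%), CH2Cl2 (1 mM), 40 °C
Reagents that add atoms: none
Why: Ring-closing metathesis releases ethylene and closes the ten-membered ring at C7=C8; the two cis-oxiranes fold the chain, and a ten-membered ring with three cis elements should take only the Z-alkene.

Step 13
Reactants: 16 cyclodecenol; 17 benzyl vinyl ether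
Product: 18 O6-bound bromoacetal, 6-O-[1-(benzyloxy)-2-bromoethyl] derivative of 16 (mixture at the acetal carbon)
Conditions: benzyl vinyl ether (4 equiv), NBS (2 equiv), CH2Cl2, −40 to 0 °C; Et3N quench
Reagents that add atoms: benzyl vinyl ether 17, C=COCc1ccccc1; N-bromosuccinimide, O=C1CCC(=O)N1Br
Why: Bromoetherification of the electron-rich enol ether, with capture of the oxocarbenium ion by the C6 hydroxyl, is the standard route to Ueno–Stork bromoacetals; the benzyl acetal can later be unmasked by hydrogenolysis, without the acid that two trisubstituted oxiranes would not tolerate.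

Step 14
Reactants: 18 bromoacetal; 19 TEMPO
Product: 20 trans-fused bicyclic benzyl acetal with the C8 TEMPO ether (8R; O8 on the same ring face as O6)
Conditions: Bu3SnH (3 equiv) and TEMPO (4 equiv) added in portions over 4 h, benzene (0.01 M), 70 °C
Reagents that add atoms: TEMPO 19, CC1(C)CCCC(C)(C)N1[O]
Why: Bu3Sn• (formed from Bu3SnH and TEMPO) abstracts bromine from 18, the primary C11 radical closes the acetal ring onto C7 in a 5-exo-trig mode, and the secondary C8 radical is trapped by TEMPO; this is the Ueno–Stork haloacetal cyclisation run with a nitroxide trap in place of hydrogen transfer. C7 is set by the O6 tether: allylic 1,3-strain keeps H6 in the plane of the Z-alkene, which a ten-membered ring allows, so O6 stands over one face and C5 under the other, and C11 should add to give the trans-fused acetal, as bromoacetals of acyclic Z-allylic alcohols do; C7 is erased in step 18 in any case. C8 is set by the nitroxide adding on the face away from the new C7–C11 bond (anti addition across the former alkene, the usual course of cyclisation–trapping), which places O8 on the same side of the ten-membered ring as O6, as in the target. The step needs ring closure to outrun capture of the uncyclised radical, which is secured by keeping TEMPO and Bu3SnH at low stationary concentration and by the fast closure of β-alkoxy radicals, and it needs that facial selectivity at C8. Neither radical sits on a carbon attached to an oxirane, so oxiranylcarbinyl ring opening cannot occur.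

Step 15
Reactants: 20 benzyl acetal
Product: 21 lactol (mixture of anomers)
Conditions: H2 (1 atm), 10% Pd/C, EtOAc, rt
Reagents that add atoms: none
Why: Hydrogenolysis of the benzylic acetal C–O bond gives the lactol under neutral conditions; there is no alkene at this stage, and the hindered N–O bond and the aliphatic oxiranes should survive Pd/C at one atmosphere.

Step 16
Reactants: 21 lactol
Product: 22 trans-fused γ-lactone with the C8 TEMPO ether
Conditions: Pr4N[RuO4] (5 mol%), N-methylmorpholine N-oxide, 4 Å molecular sieves, CH2Cl2, rt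
Reagents that add atoms: none
Why: Ley–Griffith oxidation converts the lactol to the lactone under neutral conditions and removes the acetal stereocentre.

Step 17
Reactants: 22 lactone; 23 formaldehyde
Product: 25 α-(hydroxymethyl)-α-(phenylseleno) lactone (selenium cis to H7), via α-phenylseleno lactone 24 (not isolated)
Conditions: LiN(iPr)2 (1.05 equiv), THF, −78 °C; PhSeBr (1.05 equiv); LiN(iPr)2 (1.2 equiv); CH2O (gas, from paraformaldehyde), −78 °C; aq NH4Cl
Reagents that add atoms: benzeneselenenyl bromide, Br[Se]c1ccccc1; formaldehyde 23, C=O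
Why: Reich–Grieco selenenylation of the lactone enolate is followed by aldol addition of the α-seleno enolate to formaldehyde; formaldehyde should take the face opposite the pseudo-axial H7 and leave selenium syn to H7, as alkylation of α-phenylseleno enolates of trans-fused lactones does, and no enolate bearing a β-oxygen leaving group is ever formed.

Step 18
Reactants: 25 hydroxymethyl selenide
Product: 27 α-(hydroxymethyl)butenolide (C7=C11) with the C8 TEMPO ether, via selenoxide 26 (not isolated)
Conditions: 30% H2O2, pyridine, CH2Cl2, 0 °C to rt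
Reagents that add atoms: hydrogen peroxide (stays in 26 only), OO
Why: Oxidation to the selenoxide is followed by syn elimination at or below room temperature; selenoxides eliminate away from a carbinol carbon, so H7 is the hydrogen removed and the C7=C11 butenolide should result.

Step 19
Reactants: 27 butenolide TEMPO ether
Product: 28 butenolide diol (free C8 and C13 hydroxyls)
Conditions: Zn dust, AcOH/THF/H2O (1:3:1), rt
Reagents that add atoms: none
Why: Zinc in acetic acid reduces the N–O bond of TEMPO ethers to alcohol and amine; it is run at room temperature in THF-rich medium because the oxiranes are acid-sensitive, and zinc should not reduce the butenolide.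

Step 20
Reactants: 28 diol; 29 acetyl chloride
Product: 30 C13 monoacetate (free C8 hydroxyl)
Conditions: AcCl (1.1 equiv), 2,4,6-collidine, CH2Cl2, −78 °C
Reagents that add atoms: acetyl chloride 29, CC(Cl)=O
Why: Kinetic acylation: the primary allylic hydroxyl should react far faster than the hindered secondary C8 hydroxyl under these conditions.

Step 21
Reactants: 30 monoacetate; 31 3-methylbut-2-enoic acid
Product: 32 CNP0228323.1
Conditions: 3-methylbut-2-enoic acid, EDC·HCl, DMAP, CH2Cl2, 0 °C to rt
Reagents that add atoms: 3-methylbut-2-enoic acid 31, CC(C)=CC(O)=O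
Why: Steglich esterification acylates the C8 alcohol with retention and avoids the ketene pathway by which the acid chloride gives the deconjugated ester.

**Compound list**

1 | nerol, (2Z)-3,7-dimethylocta-2,6-dien-1-ol | CC(C)=CCC/C(C)=C\CO | starting material
2 | neryl tert-butyldiphenylsilyl ether | CC(C)=CCC/C(C)=C\CO[Si](c1ccccc1)(c1ccccc1)C(C)(C)C | intermediate
3 | 6,7-epoxyneryl TBDPS ether (racemic at the oxirane) | CC1(C)OC1CC/C(C)=C\CO[Si](c1ccccc1)(c1ccccc1)C(C)(C)C | intermediate
4 | (4Z)-6-(tert-butyldiphenylsilyloxy)-4-methylhex-4-enal | O=CCC/C(C)=C\CO[Si](c1ccccc1)(c1ccccc1)C(C)(C)C | intermediate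
5 | methyl 2-[bis(2,2,2-trifluoroethoxy)phosphoryl]propanoate | COC(=O)C(C)P(=O)(OCC(F)(F)F)OCC(F)(F)F | starting material
6 | methyl (2Z,6Z)-8-(tert-butyldiphenylsilyloxy)-2,6-dimethylocta-2,6-dienoate | COC(=O)/C(C)=C\CC/C(C)=C\CO[Si](c1ccccc1)(c1ccccc1)C(C)(C)C | intermediate
7 | (2Z,6Z)-8-(tert-butyldiphenylsilyloxy)-2,6-dimethylocta-2,6-dien-1-ol | OC/C(C)=C\CC/C(C)=C\CO[Si](c1ccccc1)(c1ccccc1)C(C)(C)C | intermediate
8 | (1S,10R)-cis-epoxy alcohol (C9 hydroxymethyl) | OC[C@@]1(C)O[C@H]1CC/C(C)=C\CO[Si](c1ccccc1)(c1ccccc1)C(C)(C)C | intermediate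
9 | vinylmagnesium bromide | C=C[Mg]Br | starting material
10 | epoxy triflate of 8 | FC(F)(F)S(=O)(=O)OC[C@@]1(C)O[C@H]1CC/C(C)=C\CO[Si](c1ccccc1)(c1ccccc1)C(C)(C)C | intermediate (not isolated)
11 | (1S,10R)-allyl epoxide, silyl ether | C=CC[C@@]1(C)O[C@H]1CC/C(C)=C\CO[Si](c1ccccc1)(c1ccccc1)C(C)(C)C | intermediate
12 | (1S,10R)-allyl epoxide, free Z-allylic alcohol | C=CC[C@@]1(C)O[C@H]1CC/C(C)=C\CO | intermediate
13 | (1S,4S,5R,10R)-bis-epoxy alcohol | C=CC[C@@]1(C)O[C@H]1CC[C@]1(C)O[C@@H]1CO | intermediate
14 | bis-epoxy aldehyde (C6 formyl; oxirane geometry as in 13) | C=CC[C@@]1(C)O[C@H]1CC[C@]1(C)O[C@@H]1C=O | intermediate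
15 | (6R)-dienol, anti to the C4–C5 oxirane oxygen | C=CC[C@@]1(C)O[C@H]1CC[C@]1(C)O[C@@H]1[C@H](O)C=C | intermediate
16 | (1S,4S,5R,6R,10R,7Z)-1,10:4,5-diepoxycyclodec-7-en-6-ol | O[C@@H]1/C=C\C[C@@]2(C)O[C@H]2CC[C@]2(C)O[C@H]12 | intermediate
17 | benzyl vinyl ether | C=COCc1ccccc1 | starting material
18 | O6-bound benzyl bromoacetal of 16 (acetal carbon as a mixture) | BrCC(OCc1ccccc1)O[C@@H]1/C=C\C[C@@]2(C)O[C@H]2CC[C@]2(C)O[C@H]12 | intermediate
19 | TEMPO, (2,2,6,6-tetramethylpiperidin-1-yl)oxyl | CC1(C)CCCC(C)(C)N1[O] | starting material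
20 | trans-fused bicyclic benzyl acetal, C8 TEMPO ether (8R) | c1ccccc1COC1C[C@H]2[C@H](ON3C(C)(C)CCCC3(C)C)C[C@@]3(C)O[C@H]3CC[C@]3(C)O[C@@H]3[C@@H]2O1 | intermediate
21 | lactol | OC1C[C@H]2[C@H](ON3C(C)(C)CCCC3(C)C)C[C@@]3(C)O[C@H]3CC[C@]3(C)O[C@@H]3[C@@H]2O1 | intermediate
22 | trans-fused γ-lactone, C8 TEMPO ether | O=C1C[C@H]2[C@H](ON3C(C)(C)CCCC3(C)C)C[C@@]3(C)O[C@H]3CC[C@]3(C)O[C@@H]3[C@@H]2O1 | intermediate
23 | formaldehyde | C=O | starting material
24 | α-phenylseleno lactone (C11 as a mixture) | O=C1C([Se]c4ccccc4)[C@H]2[C@H](ON3C(C)(C)CCCC3(C)C)C[C@@]3(C)O[C@H]3CC[C@]3(C)O[C@@H]3[C@@H]2O1 | intermediate (not isolated)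
25 | α-(hydroxymethyl)-α-(phenylseleno) lactone, Se cis to H7 | O=C1[C@](CO)([Se]c4ccccc4)[C@H]2[C@H](ON3C(C)(C)CCCC3(C)C)C[C@@]3(C)O[C@H]3CC[C@]3(C)O[C@@H]3[C@@H]2O1 | intermediate
26 | selenoxide of 25 | O=C1[C@](CO)([Se](=O)c4ccccc4)[C@H]2[C@H](ON3C(C)(C)CCCC3(C)C)C[C@@]3(C)O[C@H]3CC[C@]3(C)O[C@@H]3[C@@H]2O1 | intermediate (not isolated)
27 | α-(hydroxymethyl)butenolide, C8 TEMPO ether | O=C1C(CO)=C2[C@H](ON3C(C)(C)CCCC3(C)C)C[C@@]3(C)O[C@H]3CC[C@]3(C)O[C@@H]3[C@@H]2O1 | intermediate
28 | butenolide diol | O=C1C(CO)=C2[C@H](O)C[C@@]3(C)O[C@H]3CC[C@]3(C)O[C@@H]3[C@@H]2O1 | intermediate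
29 | acetyl chloride | CC(Cl)=O | starting material
30 | C13 monoacetate, free C8 hydroxyl | CC(=O)OCC1=C2[C@H](O)C[C@@]3(C)O[C@H]3CC[C@]3(C)O[C@@H]3[C@@H]2OC1=O | intermediate
31 | 3-methylbut-2-enoic acid | CC(C)=CC(O)=O | starting material
32 | CNP0228323.1, (1S,4S,5R,6R,8R,10R) in germacrane numbering | CC(=O)OCC1=C2[C@@H](OC1=O)[C@H]1O[C@@]1(C)CC[C@@H]1O[C@]1(C)C[C@H]2OC(=O)C=C(C)C | target

**Step count and risks**

Total step count: 21. Longest linear sequence: 21 steps (nerol 1 to 32).

Steps most likely to fail: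

1. Step 14. The nitroxide may capture the C8 radical mainly on the other face, because the flexible ten-membered ring can present either lobe of the radical; capture of the uncyclised radical would only cost material. The fallback sets out from 18 and comes back at 32. The same radical step then delivers the 8-epi alkoxyamine acetal F1, which is taken through the chemistry of steps 15 to 20 unchanged. This gives in turn the 8-epi lactol F2, the 8-epi lactone F3, the 8-epi α-phenylseleno lactone F4 (not isolated), the 8-epi hydroxymethyl selenide F5, the 8-epi selenoxide F6 (not isolated), the 8-epi butenolide F7, the 8-epi diol F8 and the 8-epi monoacetate F9. F9 is then esterified with 31 under Mitsunobu conditions (PPh3, diisopropyl azodicarboxylate, toluene, 0 °C). This SN2 displacement at the allylic C8 installs the senecioate with inversion and gives 32.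

2. Step 12. Ring closure to the ten-membered ring may lose to intermolecular metathesis (oligomers) or be diverted by alkene isomerisation. The fallback sets out from 8 and comes back at 16; it closes the ring at C6–C7 by an intramolecular Nozaki–Hiyama–Kishi addition instead of at C7=C8. Triflate 10, made as in step 7, is displaced by LiC≡CSiMe3 (THF/DMPU, −78 °C) to give the silylalkyne F10. NIS with AgNO3 in DMF gives the iodoalkyne F11, and diimide (2-nitrobenzenesulfonyl hydrazide, Et3N) reduces it to the (Z)-vinyl iodide F12. Bu4NF gives the allylic alcohol F13, Sharpless epoxidation as in step 9 gives the bis-epoxy alcohol F14, and Dess–Martin oxidation gives the aldehyde F15. CrCl2 with catalytic NiCl2 in DMSO at high dilution then adds the vinylchromium to the aldehyde. This closes the ring with retention of the Z geometry and, by the same Felkin–Anh bias as in step 11, should form the 6R carbinol 16.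

3. Step 17. Facial selectivity in the formaldehyde addition may be the reverse of that assumed, leaving selenium anti to H7, so that no syn elimination into the ring is possible in step 18. The fallback sets out from 22 and comes back at 25; it reverses the order of the two α-substitutions. The lactone enolate (LiN(iPr)2, THF, −78 °C) is first treated with formaldehyde to give the α-(hydroxymethyl) lactone F16. Its dianion (2.2 equiv LiN(iPr)2) is then selenenylated with PhSeBr; selenium now takes the face that formaldehyde preferred, the one syn to H7, which gives 25.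

**Further compounds**

F1 | step 14 | 8-epi alkoxyamine acetal | c1ccccc1COC1C[C@H]2[C@@H](ON3C(C)(C)CCCC3(C)C)C[C@@]3(C)O[C@H]3CC[C@]3(C)O[C@@H]3[C@@H]2O1
F2 | step 14 | 8-epi lactol | OC1C[C@H]2[C@@H](ON3C(C)(C)CCCC3(C)C)C[C@@]3(C)O[C@H]3CC[C@]3(C)O[C@@H]3[C@@H]2O1
F3 | step 14 | 8-epi lactone | O=C1C[C@H]2[C@@H](ON3C(C)(C)CCCC3(C)C)C[C@@]3(C)O[C@H]3CC[C@]3(C)O[C@@H]3[C@@H]2O1
F4 | step 14 | 8-epi α-phenylseleno lactone | O=C1C([Se]c4ccccc4)[C@H]2[C@@H](ON3C(C)(C)CCCC3(C)C)C[C@@]3(C)O[C@H]3CC[C@]3(C)O[C@@H]3[C@@H]2O1
F5 | step 14 | 8-epi hydroxymethyl selenide | O=C1[C@](CO)([Se]c4ccccc4)[C@H]2[C@@H](ON3C(C)(C)CCCC3(C)C)C[C@@]3(C)O[C@H]3CC[C@]3(C)O[C@@H]3[C@@H]2O1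
F6 | step 14 | 8-epi selenoxide | O=C1[C@](CO)([Se](=O)c4ccccc4)[C@H]2[C@@H](ON3C(C)(C)CCCC3(C)C)C[C@@]3(C)O[C@H]3CC[C@]3(C)O[C@@H]3[C@@H]2O1
F7 | step 14 | 8-epi butenolide TEMPO ether | O=C1C(CO)=C2[C@@H](ON3C(C)(C)CCCC3(C)C)C[C@@]3(C)O[C@H]3CC[C@]3(C)O[C@@H]3[C@@H]2O1
F8 | step 14 | 8-epi diol | O=C1C(CO)=C2[C@@H](O)C[C@@]3(C)O[C@H]3CC[C@]3(C)O[C@@H]3[C@@H]2O1
F9 | step 14 | 8-epi monoacetate | CC(=O)OCC1=C2[C@@H](O)C[C@@]3(C)O[C@H]3CC[C@]3(C)O[C@@H]3[C@@H]2OC1=O
F10 | step 12 | silylalkyne | C[Si](C)(C)C#CC[C@@]1(C)O[C@H]1CC/C(C)=C\CO[Si](c1ccccc1)(c1ccccc1)C(C)(C)C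
F11 | step 12 | iodoalkyne | IC#CC[C@@]1(C)O[C@H]1CC/C(C)=C\CO[Si](c1ccccc1)(c1ccccc1)C(C)(C)C
F12 | step 12 | (Z)-vinyl iodide | I/C=C\C[C@@]1(C)O[C@H]1CC/C(C)=C\CO[Si](c1ccccc1)(c1ccccc1)C(C)(C)C
F13 | step 12 | vinyl iodide allylic alcohol | I/C=C\C[C@@]1(C)O[C@H]1CC/C(C)=C\CO
F14 | step 12 | vinyl iodide bis-epoxy alcohol | I/C=C\C[C@@]1(C)O[C@H]1CC[C@]1(C)O[C@@H]1CO
F15 | step 12 | vinyl iodide bis-epoxy aldehyde | I/C=C\C[C@@]1(C)O[C@H]1CC[C@]1(C)O[C@@H]1C=O
F16 | step 17 | α-(hydroxymethyl) lactone (C11 as a mixture) | O=C1C(CO)[C@H]2[C@H](ON3C(C)(C)CCCC3(C)C)C[C@@]3(C)O[C@H]3CC[C@]3(C)O[C@@H]3[C@@H]2O1
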